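**Retrosynthetic overview**

1. The target is the (6R,7R,8R) 6,12-germacranolide with both ring double bonds cis in the ring (C1=C10 and C4=C5, each E by CIP), C14 and C15 as CH2OH, an 8-O-isovalerate and a C11=C13 methylene. The last operations are C13 methylenation, O8 acylation and desilylation.
2. The strategy rests on one feature: the carbinol C8 is bonded to C7, the β-carbon of the five-membered C12 lactone (O–C6, C7, C11, C12). Cutting C7–C8 gives a C8 aldehyde tethered to a C6-substituted butenolide (C7=C11), and a SmI2 ketyl–olefin coupling closes the ten-membered carbocycle C1–C10 onto the lactone.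
3. The butenolide comes from acrylate ring-closing metathesis on the C6 carbinol. The C3–C4 bond comes from a B-alkyl Suzuki–Miyaura coupling of a (Z)-alkenyl iodide (C4) with a homoallylic borane (C3).
4. East fragment: enantioselective alkynylation of acrolein sets C6, and hydroxyl-directed trans-hydroalumination/iodination fixes the C4=C5 geometry. West fragment: but-3-yn-1-ol, hydroxymethylation, anti-carbomagnesiation with vinylmagnesium chloride (fixes C1=C10), then hydroboration to the C8 oxygen.
5. Ring order: the five-membered lactone first (step 13), the ten-membered ring second (step 16).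

Key step: step 16

Remark: germacranolide numbering is used for all intermediates (C14 on C10, C15 on C4); the ProPhenol antipode in step 9 is assumed to be the one that gives the S carbinol, to be confirmed by Mosher ester analysis.

**Route**

Step 1
Reactants: 1 but-3-yn-1-ol
Product: 2 (but-3-yn-1-yloxy)triethylsilane
Conditions: Et3SiCl, imidazole, CH2Cl2, 0 °C to rt
Reagents that add atoms: chlorotriethylsilane, CC[Si](Cl)(CC)CC
Why: Standard silylation of a primary alcohol, the triethylsilyl ether being chosen because it can later be cleaved in the presence of tert-butyldimethylsilyl ethers.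

Step 2
Reactants: 2 (but-3-yn-1-yloxy)triethylsilane; 3 formaldehyde (as paraformaldehyde)
Product: 4 5-(triethylsilyloxy)pent-2-yn-1-ol
Conditions: n-BuLi, THF, −78 °C; (CH2O)n, −78 °C to rt; H2O
Reagents that add atoms: none
Why: Addition of the lithium acetylide to formaldehyde (alkyne hydroxymethylation) installs C14 and the propargylic hydroxyl that directs the next step.

Step 3
Reactants: 4 5-(triethylsilyloxy)pent-2-yn-1-ol; 5 vinylmagnesium chloride
Product: 7 (E)-2-ethenyl-5-(triethylsilyloxy)pent-2-en-1-ol, via cyclic alkenylmagnesium alkoxide 6 (not isolated)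
Conditions: CH2=CHMgCl (4 equiv), THF–toluene, 70 °C; then aq NH4Cl, 0 °C
Reagents that add atoms: none
Why: Alkoxide-directed anti-carbomagnesiation of a propargylic alcohol puts the vinyl group (C9, C8) on C10 and magnesium on C1 in a five-membered chelate, so that after protonation C9 is cis to C2 and the C14 oxygen trans to C2, which is the C1=C10 geometry of the target.

Step 4
Reactants: 7 (E)-2-ethenyl-5-(triethylsilyloxy)pent-2-en-1-ol
Product: 8 tert-butyldimethylsilyl ether of 7
Conditions: TBSCl, imidazole, DMF, rt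
Reagents that add atoms: tert-butyldimethylsilyl chloride, CC(C)(C)[Si](C)(C)Cl
Why: Routine silylation of the primary allylic C14 alcohol, which stays protected to the last step.

Step 5
Reactants: 8 tert-butyldimethylsilyl ether of 7
Product: 10 (E)-3-(tert-butyldimethylsilyloxymethyl)-6-(triethylsilyloxy)hex-3-en-1-ol, via B-alkyl-9-BBN borane 9 (not isolated)
Conditions: 9-BBN-H, THF, 0 °C to rt; then NaOH, H2O2, 0 °C
Reagents that add atoms: hydrogen peroxide, OO
Why: Hydroboration–oxidation with the bulky 9-BBN attacks only the terminal carbon of the monosubstituted vinyl group of the diene and leaves the trisubstituted alkene, giving the primary C8 alcohol.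

Step 6
Reactants: 10 (E)-3-(tert-butyldimethylsilyloxymethyl)-6-(triethylsilyloxy)hex-3-en-1-ol
Product: 11 4-methoxybenzyl ether of 10
Conditions: NaH, 4-MeOC6H4CH2Cl, n-Bu4NI (cat.), THF–DMF, 0 °C to rt
Reagents that add atoms: 4-methoxybenzyl chloride, COc1ccc(CCl)cc1
Why: Williamson etherification masks the C8 oxygen with a group that survives organolithium, palladium and ruthenium chemistry and is later removed oxidatively under neutral conditions.

Step 7
Reactants: 11 4-methoxybenzyl ether of 10
Product: 12 (E)-4-(tert-butyldimethylsilyloxymethyl)-6-(4-methoxybenzyloxy)hex-3-en-1-ol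
Conditions: PPTS (cat.), MeOH–CH2Cl2, 0 °C
Reagents that add atoms: none
Why: Acid-catalysed methanolysis cleaves a primary triethylsilyl ether much faster than a tert-butyldimethylsilyl ether, freeing only the C3 hydroxyl.

Step 8
Reactants: 12 (E)-4-(tert-butyldimethylsilyloxymethyl)-6-(4-methoxybenzyloxy)hex-3-en-1-ol
Product: 13 (E)-1-iodo-4-(tert-butyldimethylsilyloxymethyl)-6-(4-methoxybenzyloxy)hex-3-ene
Conditions: I2, PPh3, imidazole, CH2Cl2, 0 °C to rt
Reagents that add atoms: iodine, II
Why: Appel-type iodination of a primary alcohol under neutral conditions gives the homoallylic iodide needed for the fragment union.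

Step 9
Reactants: 14 tert-butyldimethyl(prop-2-yn-1-yloxy)silane; 15 acrolein
Product: 16 (S)-6-(tert-butyldimethylsilyloxy)hex-1-en-4-yn-3-ol
Conditions: Me2Zn, ProPhenol ligand (10 mol %), Ph3PO (20 mol %), toluene, 0 °C, slow addition of 15
Reagents that add atoms: none
Why: Zinc–ProPhenol catalysed enantioselective alkynylation of an α,β-unsaturated aldehyde, in which the chiral dinuclear zinc catalyst selects the aldehyde face and sets C6 (S).

Step 10
Reactants: 16 (S)-6-(tert-butyldimethylsilyloxy)hex-1-en-4-yn-3-ol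
Product: 18 (3S,4Z)-6-(tert-butyldimethylsilyloxy)-5-iodohexa-1,4-dien-3-ol, via sodium alkenylalanate 17 (not isolated)
Conditions: NaAlH2(OCH2CH2OMe)2, THF, 0 °C to rt; then I2, THF, −78 to 0 °C
Reagents that add atoms: iodine, II
Why: Hydroxyl-directed trans-hydroalumination of the propargylic alcohol places aluminium on the distal alkyne carbon (C4) in a five-membered alkoxyaluminate, and iodinolysis with retention gives the Z iodide with iodine cis to C6, while C6 is untouched.

Step 11
Reactants: 13 (E)-1-iodo-4-(tert-butyldimethylsilyloxymethyl)-6-(4-methoxybenzyloxy)hex-3-ene; 18 (3S,4Z)-6-(tert-butyldimethylsilyloxy)-5-iodohexa-1,4-dien-3-ol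
Product: 21 (3S,4E,8E)-5,9-bis(tert-butyldimethylsilyloxymethyl)-11-(4-methoxybenzyloxy)undeca-1,4,8-trien-3-ol, via alkyllithium 19 (not isolated), via lithium methoxyborinate 20 (not isolated)
Conditions: 13, t-BuLi (2.1 equiv), Et2O, −78 °C; B-methoxy-9-BBN, THF, −78 °C to rt; then 18, Pd(dppf)Cl2 (5 mol %), AsPh3, aq K3PO4, DMF, rt
Reagents that add atoms: none
Why: B-alkyl Suzuki–Miyaura coupling, in which the borinate made by lithium–iodine exchange and boron capture transfers its primary alkyl group to the alkenyl iodide with retention of geometry, so that C3 ends up cis to C6 and the free C6 hydroxyl is tolerated.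

Step 12
Reactants: 21 (3S,4E,8E)-5,9-bis(tert-butyldimethylsilyloxymethyl)-11-(4-methoxybenzyloxy)undeca-1,4,8-trien-3-ol; 22 acryloyl chloride
Product: 23 acrylate of 21
Conditions: CH2=CHCOCl, i-Pr2NEt, CH2Cl2, −78 to 0 °C
Reagents that add atoms: none
Why: Acylation of the secondary bis-allylic alcohol at low temperature with a hindered amine base brings in C11 and C12 without ionisation or transposition at C6.

Step 13
Reactants: 23 acrylate of 21
Product: 24 (5S)-5-[(1E,5E)-2,6-bis(tert-butyldimethylsilyloxymethyl)-8-(4-methoxybenzyloxy)octa-1,5-dienyl]furan-2(5H)-one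
Conditions: second-generation Grubbs catalyst (5 mol %), CH2Cl2 (5 mM), 40 °C
Reagents that add atoms: none
Why: Ring-closing metathesis between the acrylate and the C7=C11 vinyl group closes the butenolide with loss of ethene, the two trisubstituted alkenes being too hindered to take part and C6 not being touched.

Step 14
Reactants: 24 (5S)-5-[(1E,5E)-2,6-bis(tert-butyldimethylsilyloxymethyl)-8-(4-methoxybenzyloxy)octa-1,5-dienyl]furan-2(5H)-one
Product: 25 (5S)-5-[(1E,5E)-2,6-bis(tert-butyldimethylsilyloxymethyl)-8-hydroxyocta-1,5-dienyl]furan-2(5H)-one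
Conditions: DDQ, CH2Cl2–pH 7 phosphate buffer (10:1), 0 °C
Reagents that add atoms: none
Why: Oxidative cleavage of the 4-methoxybenzyl ether under buffered, near-neutral conditions spares the silyl ethers and the base-sensitive γ-alkenyl butenolide, whose C6 hydrogen would be epimerised by base.

Step 15
Reactants: 25 (5S)-5-[(1E,5E)-2,6-bis(tert-butyldimethylsilyloxymethyl)-8-hydroxyocta-1,5-dienyl]furan-2(5H)-one
Product: 26 (3E,7E)-3,7-bis(tert-butyldimethylsilyloxymethyl)-8-[(2S)-5-oxo-2,5-dihydrofuran-2-yl]octa-3,7-dienal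
Conditions: Dess–Martin periodinane, NaHCO3, CH2Cl2, 0 °C to rt; used at once
Reagents that add atoms: none
Why: Dess–Martin oxidation under bicarbonate buffer gives the β,γ-unsaturated C8 aldehyde without migration of the C1=C10 double bond into conjugation.

Step 16
Reactants: 26 (3E,7E)-3,7-bis(tert-butyldimethylsilyloxymethyl)-8-[(2S)-5-oxo-2,5-dihydrofuran-2-yl]octa-3,7-dienal
Product: 27 (3aR,4R,6E,10E,11aR)-6,10-bis(tert-butyldimethylsilyloxymethyl)-4-hydroxy-3a,4,5,8,9,11a-hexahydrocyclodeca[b]furan-2(3H)-one (the 6R,7R,8R trans-fused lactone with free 8-OH and C11 methylene)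
Conditions: SmI2 (3 equiv), HMPA (12 equiv), t-BuOH (2.5 equiv), THF, −78 °C, syringe-pump addition of 26 to 2 mM final concentration; aq NH4Cl at −78 °C
Reagents that add atoms: none
Why: Proposed new method: SmI2 (divalent samarium) activated by HMPA reduces the C8 aldehyde reversibly to a ketyl radical, which adds to C7, the β-carbon of the butenolide, and a second electron turns the resulting C11 radical into a trivalent samarium enolate that tert-butanol protonates, so that the C7–C8 bond, the ten-membered ring and two stereocentres arise in one operation. The closest known reaction type is the SmI2 ketyl–olefin cyclisation onto enoates, established for five- to eight-membered rings, together with SmI2 Barbier and Reformatsky macrocyclisations; a ketyl–olefin closure of a ten-membered carbocycle is not established. The ring closes in the 10-exo-trig mode, C11 staying outside the new ring, helped by the two cis trisubstituted alkenes (C1=C10 and C4=C5), which fold the chain and bring C8 close to C7, and by slow addition at about 2 mM, which suppresses pinacol dimerisation. C7 is controlled by the C6 stereocentre: the chain leaves C6 on one face of the flat butenolide and the ketyl is expected to bond to C7 from the opposite face, which gives the trans-fused lactone (7R) typical of 6,12-germacranolides and avoids the strain of a cis fusion. C8 is controlled by the orientation of the ketyl in that transition state, in which the bulky O–Sm(HMPA)n group should point away from C11 and the lactone carbonyl while C9 lies anti to C6, an arrangement that leads to the 8R carbinol. The step needs electron transfer to the aldehyde and not to the butenolide, secured because aldehydes are reduced far faster than enoates, and conjugate attack at C7 in preference to simple reduction, secured by the electron-poor butenolide double bond as radical acceptor.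

Step 17
Reactants: 27 the 6R,7R,8R hydroxy lactone; 28 N,N-dimethylmethyleneiminium iodide (Eschenmoser's salt)
Product: 31 (3aR,4R,6E,10E,11aR)-6,10-bis(tert-butyldimethylsilyloxymethyl)-4-hydroxy-3-methylidene-3a,4,5,8,9,11a-hexahydrocyclodeca[b]furan-2(3H)-one, via Mannich base 29 (not isolated), via trimethylammonium iodide 30 (not isolated)
Conditions: 27 added to LiN(i-Pr)2 (2.3 equiv), THF, −78 °C; 28 (3 equiv), −78 °C to rt; then MeI, MeOH, rt; then aq NaHCO3, CH2Cl2
Reagents that add atoms: none
Why: α-Methylenation of a γ-lactone by Mannich reaction of its lithium enolate with Eschenmoser's salt and Hofmann-type elimination of the quaternised amine, with the C8 hydroxyl carried as its lithium alkoxide (dianion) and C7 and C8 left unchanged.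

Step 18
Reactants: 31 the α-methylene hydroxy lactone; 32 3-methylbutanoic anhydride
Product: 33 8-O-(3-methylbutanoyl) ester of 31
Conditions: (i-PrCH2CO)2O, Et3N, DMAP (cat.), CH2Cl2, 0 °C to rt
Reagents that add atoms: none
Why: DMAP-catalysed acylation of the secondary C8 alcohol proceeds with retention at C8 and, with only amine bases present, without the alkoxide that could move the lactone from O6 to O8.

Step 19
Reactants: 33 8-O-(3-methylbutanoyl) ester of 31
Product: 34 (3aR,4R,6E,10E,11aR)-6,10-bis(hydroxymethyl)-3-methylidene-2-oxo-2,3,3a,4,5,8,9,11a-octahydrocyclodeca[b]furan-4-yl 3-methylbutanoate (target)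
Conditions: HF·pyridine, pyridine, THF, 0 °C to rt
Reagents that add atoms: none
Why: Buffered fluoride cleavage of the two primary allylic silyl ethers is mild enough to leave the ester and the α-methylene lactone intact.

**Compound list**

1 | but-3-yn-1-ol | C#CCCO | starting material
2 | (but-3-yn-1-yloxy)triethylsilane | C#CCCO[Si](CC)(CC)CC | intermediate
3 | formaldehyde (as paraformaldehyde) | C=O | starting material
4 | 5-(triethylsilyloxy)pent-2-yn-1-ol | OCC#CCCO[Si](CC)(CC)CC | intermediate
5 | vinylmagnesium chloride | C=C[Mg]Cl | starting material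
6 | cyclic alkenylmagnesium alkoxide (4-ethenyl-3-[2-(triethylsilyloxy)ethyl]-2,5-dihydro-1,2-oxamagnesole) | C=CC1=C(CCO[Si](CC)(CC)CC)[Mg]OC1 | intermediate
7 | (E)-2-ethenyl-5-(triethylsilyloxy)pent-2-en-1-ol | OC/C(C=C)=C/CCO[Si](CC)(CC)CC | intermediate
8 | tert-butyldimethylsilyl ether of 7 | C=C/C(CO[Si](C)(C)C(C)(C)C)=C\CCO[Si](CC)(CC)CC | intermediate
9 | B-alkyl-9-BBN borane from 8 (boron on C8) | B1(CC/C(CO[Si](C)(C)C(C)(C)C)=C\CCO[Si](CC)(CC)CC)C2CCCC1CCC2 | intermediate
10 | (E)-3-(tert-butyldimethylsilyloxymethyl)-6-(triethylsilyloxy)hex-3-en-1-ol | OCC/C(CO[Si](C)(C)C(C)(C)C)=C\CCO[Si](CC)(CC)CC | intermediate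
11 | 4-methoxybenzyl ether of 10 | COc1ccc(COCC/C(CO[Si](C)(C)C(C)(C)C)=C\CCO[Si](CC)(CC)CC)cc1 | intermediate
12 | (E)-4-(tert-butyldimethylsilyloxymethyl)-6-(4-methoxybenzyloxy)hex-3-en-1-ol | COc1ccc(COCC/C(CO[Si](C)(C)C(C)(C)C)=C\CCO)cc1 | intermediate
13 | (E)-1-iodo-4-(tert-butyldimethylsilyloxymethyl)-6-(4-methoxybenzyloxy)hex-3-ene | COc1ccc(COCC/C(CO[Si](C)(C)C(C)(C)C)=C\CCI)cc1 | intermediate
14 | tert-butyldimethyl(prop-2-yn-1-yloxy)silane | C#CCO[Si](C)(C)C(C)(C)C | starting material
15 | acrolein | C=CC=O | starting material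
16 | (S)-6-(tert-butyldimethylsilyloxy)hex-1-en-4-yn-3-ol | C=C[C@H](O)C#CCO[Si](C)(C)C(C)(C)C | intermediate
17 | sodium alkenylalanate (cyclic alkoxyaluminate, aluminium on C4) | C=C[C@@H]1O[Al-](OCCOC)(OCCOC)C(CO[Si](C)(C)C(C)(C)C)=C1.[Na+] | intermediate
18 | (3S,4Z)-6-(tert-butyldimethylsilyloxy)-5-iodohexa-1,4-dien-3-ol | C=C[C@H](O)/C=C(\I)CO[Si](C)(C)C(C)(C)C | intermediate
19 | homoallylic alkyllithium from 13 | [Li]CC/C=C(CO[Si](C)(C)C(C)(C)C)\CCOCc1ccc(OC)cc1 | intermediate
20 | lithium B-alkyl-B-methoxy-9-BBN borinate | [Li+].CO[B-]1(CC/C=C(CO[Si](C)(C)C(C)(C)C)\CCOCc2ccc(OC)cc2)C2CCCC1CCC2 | intermediate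
21 | (3S,4E,8E)-5,9-bis(tert-butyldimethylsilyloxymethyl)-11-(4-methoxybenzyloxy)undeca-1,4,8-trien-3-ol | C=C[C@H](O)/C=C(CO[Si](C)(C)C(C)(C)C)\CC/C=C(CO[Si](C)(C)C(C)(C)C)\CCOCc1ccc(OC)cc1 | intermediate
22 | acryloyl chloride | C=CC(Cl)=O | starting material
23 | acrylate of 21 | C=C[C@H](OC(=O)C=C)/C=C(CO[Si](C)(C)C(C)(C)C)\CC/C=C(CO[Si](C)(C)C(C)(C)C)\CCOCc1ccc(OC)cc1 | intermediate
24 | (5S)-5-[(1E,5E)-2,6-bis(tert-butyldimethylsilyloxymethyl)-8-(4-methoxybenzyloxy)octa-1,5-dienyl]furan-2(5H)-one | COc1ccc(COCC/C(CO[Si](C)(C)C(C)(C)C)=C\CC/C(CO[Si](C)(C)C(C)(C)C)=C\[C@H]2OC(=O)C=C2)cc1 | intermediate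
25 | (5S)-5-[(1E,5E)-2,6-bis(tert-butyldimethylsilyloxymethyl)-8-hydroxyocta-1,5-dienyl]furan-2(5H)-one | OCC/C(CO[Si](C)(C)C(C)(C)C)=C\CC/C(CO[Si](C)(C)C(C)(C)C)=C\[C@H]1OC(=O)C=C1 | intermediate
26 | (3E,7E)-3,7-bis(tert-butyldimethylsilyloxymethyl)-8-[(2S)-5-oxo-2,5-dihydrofuran-2-yl]octa-3,7-dienal (key-step precursor) | O=CC/C(CO[Si](C)(C)C(C)(C)C)=C\CC/C(CO[Si](C)(C)C(C)(C)C)=C\[C@H]1OC(=O)C=C1 | intermediate
27 | (3aR,4R,6E,10E,11aR)-6,10-bis(tert-butyldimethylsilyloxymethyl)-4-hydroxy-3a,4,5,8,9,11a-hexahydrocyclodeca[b]furan-2(3H)-one (key-step product) | C1C(=O)O[C@@H]2/C=C(/CO[Si](C)(C)C(C)(C)C)CC/C=C(/CO[Si](C)(C)C(C)(C)C)C[C@@H](O)[C@@H]12 | intermediate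
28 | N,N-dimethylmethyleneiminium iodide (Eschenmoser's salt) | C=[N+](C)C.[I-] | starting material
29 | Mannich base, 11-(dimethylaminomethyl) derivative of 27 (CH2N expected trans to C8) | CN(C)C[C@@H]1C(=O)O[C@@H]2/C=C(/CO[Si](C)(C)C(C)(C)C)CC/C=C(/CO[Si](C)(C)C(C)(C)C)C[C@@H](O)[C@@H]12 | intermediate
30 | trimethylammonium iodide of 29 | C[N+](C)(C)C[C@@H]1C(=O)O[C@@H]2/C=C(/CO[Si](C)(C)C(C)(C)C)CC/C=C(/CO[Si](C)(C)C(C)(C)C)C[C@@H](O)[C@@H]12.[I-] | intermediate
31 | (3aR,4R,6E,10E,11aR)-6,10-bis(tert-butyldimethylsilyloxymethyl)-4-hydroxy-3-methylidene-3a,4,5,8,9,11a-hexahydrocyclodeca[b]furan-2(3H)-one | C=C1C(=O)O[C@@H]2/C=C(/CO[Si](C)(C)C(C)(C)C)CC/C=C(/CO[Si](C)(C)C(C)(C)C)C[C@@H](O)[C@@H]12 | intermediate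
32 | 3-methylbutanoic anhydride | CC(C)CC(=O)OC(=O)CC(C)C | starting material
33 | 8-O-(3-methylbutanoyl) ester of 31 | C=C1C(=O)O[C@@H]2/C=C(/CO[Si](C)(C)C(C)(C)C)CC/C=C(/CO[Si](C)(C)C(C)(C)C)C[C@@H](OC(=O)CC(C)C)[C@@H]12 | intermediate
34 | (3aR,4R,6E,10E,11aR)-6,10-bis(hydroxymethyl)-3-methylidene-2-oxo-2,3,3a,4,5,8,9,11a-octahydrocyclodeca[b]furan-4-yl 3-methylbutanoate | C=C1C(=O)O[C@@H]2/C=C(/CO)CC/C=C(/CO)C[C@@H](OC(=O)CC(C)C)[C@@H]12 | target

**Step count**

Total: 19 steps. Longest linear sequence: 17 steps (steps 1–8 and 11–19); the east fragment takes 2 steps (9 and 10).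

**Steps most likely to fail**

Step 16 (ten-membered ring closure). The ketyl may be reduced on to the C8 alcohol or dimerise to the pinacol before the slow 10-exo closure occurs, or the butenolide may be reduced with loss of the C6 oxygen; closure with poor control at C8 is also possible.

Step 17 (α-methylenation through the dianion). The lithium alkoxide at C8 may attack C12 before the enolate has formed and move the lactone from O6 to O8, or the dianion may form incompletely. The fallback sets out from 27 and comes back at 31, with the hydroxyl masked. Me3SiCl and imidazole (CH2Cl2, 0 °C) give the 8-O-trimethylsilyl ether of 27 F1. LiN(i-Pr)2 (1.2 equiv, THF, −78 °C) and Eschenmoser's salt give the Mannich base of F1 F2, MeI gives its trimethylammonium iodide F3, and aq NaHCO3 gives the 8-O-trimethylsilyl ether of 31 F4. Citric acid in MeOH at 0 °C removes the trimethylsilyl group without touching the tert-butyldimethylsilyl ethers and gives 31.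

Step 9 (enantioselective alkynylation of acrolein). Acrolein may oligomerise under the zinc alkoxide conditions, or the addition may proceed with low enantioselectivity. The fallback sets out from 14 and 15 and comes back at 16. The lithium acetylide of 14 (n-BuLi, THF, −78 °C) is added to acrolein to give racemic 6-(tert-butyldimethylsilyloxy)hex-1-en-4-yn-3-ol F5. This is resolved by lipase-catalysed acetylation (Burkholderia cepacia lipase, vinyl acetate, hexane, rt, to about 55% conversion). The usual enantiopreference of lipases for secondary alcohols should acetylate the R enantiomer to the (R)-acetate F6 and leave 16, which is separated by chromatography and checked by Mosher ester analysis.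

**Further compounds**

F1 | step 17 | 8-O-trimethylsilyl ether of 27 | C1C(=O)O[C@@H]2/C=C(/CO[Si](C)(C)C(C)(C)C)CC/C=C(/CO[Si](C)(C)C(C)(C)C)C[C@@H](O[Si](C)(C)C)[C@@H]12
F2 | step 17 | Mannich base of F1 (11-dimethylaminomethyl) | CN(C)C[C@@H]1C(=O)O[C@@H]2/C=C(/CO[Si](C)(C)C(C)(C)C)CC/C=C(/CO[Si](C)(C)C(C)(C)C)C[C@@H](O[Si](C)(C)C)[C@@H]12
F3 | step 17 | trimethylammonium iodide of F2 | C[N+](C)(C)C[C@@H]1C(=O)O[C@@H]2/C=C(/CO[Si](C)(C)C(C)(C)C)CC/C=C(/CO[Si](C)(C)C(C)(C)C)C[C@@H](O[Si](C)(C)C)[C@@H]12.[I-]
F4 | step 17 | 8-O-trimethylsilyl ether of 31 | C=C1C(=O)O[C@@H]2/C=C(/CO[Si](C)(C)C(C)(C)C)CC/C=C(/CO[Si](C)(C)C(C)(C)C)C[C@@H](O[Si](C)(C)C)[C@@H]12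
F5 | step 9 | racemic 6-(tert-butyldimethylsilyloxy)hex-1-en-4-yn-3-ol | C=CC(O)C#CCO[Si](C)(C)C(C)(C)C
F6 | step 9 | (R)-6-(tert-butyldimethylsilyloxy)hex-1-en-4-yn-3-yl acetate | C=C[C@@H](OC(C)=O)C#CCO[Si](C)(C)C(C)(C)C
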